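## Retrosynthetic overview

1. Labels: C1 (C=O), C2 (pentenyl), C3 (ester chain), C4 (CHOH), C5 (CHBr) of the only ring, the cyclopent-2-enone; the same labels are used for the acyclic precursors.
2. C5–Br is traced back to C5(Br)(CO2tBu) and then C5H(CO2tBu): a traceless carboxyl makes C5 the α-carbon of a β-keto ester, which opens the ring at C1–C5 (retro-Dieckmann); C4–OH is traced back to C4–B.
3. Key disconnection: C1–C5 together with C4–B, back to the achiral, acyclic dienedioate 8. In the forward direction an enantioselective copper-catalysed conjugate borylation at C4 generates the C5 enolate, which closes the only ring onto the C1 ester (borylative Dieckmann).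
4. Enabling feature: C1=O and C4–O are 1,3-related across C5, and C1 and C4 are held cis by the tetrasubstituted C2=C3 double bond, so a C5 enolate lies within reach of C1 (5-exo-trig).
5. 8 comes from the Z-enol triflate 6 and tert-butyl acrylate (Heck, C3–C4); 6 from β-keto ester 4; 4 from Claisen acylation of ester 1 with acid chloride 2 (C2–C3).

Key step: step 4

Assumption: the trans C4/C5 arrangement of the target is taken to be the more stable C5 epimer of this enolisable α-bromo ketone, so that acid-mediated enolisation converges on it.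

## Route

Step 1
Reactants: 1 ethyl (4Z)-hept-4-enoate; 2 methyl 9-chloro-9-oxononanoate
Product: 4 ethyl (4Z)-2-(9-methoxy-9-oxononanoyl)hept-4-enoate, via lithium enolate 3 (not isolated)
Conditions: LDA (2.1 equiv), 1 (2.1 equiv), THF, −78 °C; then 2 (1.0 equiv), −78 °C; aq. NH4Cl
Reagents that add atoms: none
Why: Crossed Claisen C-acylation of a pre-formed lithium ester enolate by an acid chloride should give the β-keto ester (C2–C3 bond), the second equivalent of enolate taking up its acidic proton, while the saturated methyl ester of 2 is far less electrophilic than the acyl chloride at −78 °C; the new C2 centre is racemic and is destroyed in step 2.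

Step 2
Reactants: 4 ethyl (4Z)-2-(9-methoxy-9-oxononanoyl)hept-4-enoate
Product: 6 1-ethyl 11-methyl (2Z)-2-[(2Z)-pent-2-en-1-yl]-3-{[(trifluoromethyl)sulfonyl]oxy}undec-2-enedioate, via sodium enolate 5 (not isolated)
Conditions: NaH (1.1 equiv), toluene, 0 °C; then Tf2O (1.1 equiv), 0 °C
Reagents that add atoms: triflic anhydride (Tf2O), O=S(=O)(OS(=O)(=O)C(F)(F)F)C(F)(F)F
Why: O-triflation of the chelated sodium Z-enolate of an α-substituted β-keto ester (enol triflate formation) in a non-polar solvent should place OTf cis to CO2Et, which fixes the geometry of the future C2=C3 double bond.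

Step 3
Reactants: 6 1-ethyl 11-methyl (2Z)-2-[(2Z)-pent-2-en-1-yl]-3-{[(trifluoromethyl)sulfonyl]oxy}undec-2-enedioate; 7 tert-butyl acrylate
Product: 8 1-tert-butyl 6-ethyl (2E,4Z)-4-(8-methoxy-8-oxooctyl)-5-[(2Z)-pent-2-en-1-yl]hexa-2,4-dienedioate
Conditions: Pd(OAc)2 (5 mol %), P(o-tol)3 (10 mol %), i-Pr2NEt (2 equiv), DMF, 70 °C
Reagents that add atoms: none
Why: Mizoroki–Heck coupling of an alkenyl triflate with an acrylate should form C3–C4 with retention of the triflate geometry and give the E-acrylate by syn-insertion and syn-β-hydride elimination, so that the C1 ester and the new C4=C5 acrylate end up cis on C2=C3.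

Step 4
Reactants: 8 1-tert-butyl 6-ethyl (2E,4Z)-4-(8-methoxy-8-oxooctyl)-5-[(2Z)-pent-2-en-1-yl]hexa-2,4-dienedioate
Product: 10 tert-butyl (5S)-5-hydroxy-4-(8-methoxy-8-oxooctyl)-2-oxo-3-[(2Z)-pent-2-en-1-yl]cyclopent-3-ene-1-carboxylate, via boronate keto ester 9 (not isolated)
Conditions: CuCl (5 mol %), (R)-DTBM-SEGPHOS (6 mol %), LiOtBu (1.2 equiv), B2pin2 (1.3 equiv), THF, −20 °C to rt; then NaBO3·4H2O, THF/H2O, 0 °C; aq. NH4Cl
Reagents that add atoms: sodium perborate tetrahydrate (oxygen of the C4 hydroxyl), [Na+].[O-]OB=O.O.O.O.O; bis(pinacolato)diboron (boryl group of 9), CC1(C)OB(OC1(C)C)B1OC(C)(C)C(C)(C)O1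
Why: Proposed new method: a ligated copper boryl (monovalent copper, from CuCl, LiOtBu and B2pin2) should add across the C4=C5 acrylate of 8 with boron at C4 and the metal at C5, and the resulting ester enolate, instead of being protonated as in the known methanol-quenched reaction, should attack the C1 ethyl ester and expel ethoxide to give the C4-boryl β-keto ester 9 as its lithium enolate, ethoxide and B2pin2 regenerating the copper boryl. The closest known reaction types are the copper-catalysed enantioselective β-borylation of α,β-unsaturated esters, the copper-catalysed borylative aldol cyclisation in which the same kind of enolate is trapped by a ketone, and the cuprate-initiated Michael–Dieckmann cyclisation of enedioates. The cyclopentenone ring is closed by forming C1–C5 in a 5-exo-trig acyl substitution (Dieckmann mode), which is possible because the Z tetrasubstituted C2=C3 bond holds C1 and C4 cis. The C4 stereocentre is set under catalyst control by enantioface-selective boryl transfer to the E-acrylate (the ligand enantiomer is chosen to give the 5S boronate, and boron is then replaced by OH with retention), whereas the ester-bearing C5 is epimerisable and is erased in step 6. The step needs chemoselectivity for the disubstituted acrylate over the tetrasubstituted C2=C3 enoate and the isolated Z-alkene, which the steric and electronic bias of copper boryl addition should secure, and ring closure faster than intermolecular Michael addition, which the cis-held ester should secure. The perborate oxidation is done only after ring closure, so that the free C4 hydroxyl never faces the C1 ester (no butenolide), and with the β-keto ester still as its enolate, which should suppress retro-aldol opening.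

Step 5
Reactants: 10 tert-butyl (5S)-5-hydroxy-4-(8-methoxy-8-oxooctyl)-2-oxo-3-[(2Z)-pent-2-en-1-yl]cyclopent-3-ene-1-carboxylate
Product: 11 tert-butyl (5R)-1-bromo-5-hydroxy-4-(8-methoxy-8-oxooctyl)-2-oxo-3-[(2Z)-pent-2-en-1-yl]cyclopent-3-ene-1-carboxylate
Conditions: NBS (1.05 equiv), CH2Cl2, 0 °C, dark, used directly after step 4
Reagents that add atoms: N-bromosuccinimide (NBS), O=C1CCC(=O)N1Br
Why: Electrophilic α-bromination of the enol-rich cyclic β-keto ester with NBS should be far faster than attack on the isolated Z-alkene or the electron-poor enone, and it makes C5 quaternary so that the ring can no longer enolise next to C4; the configuration of the new quaternary centre is of no consequence because it is erased in step 6.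

Step 6
Reactants: 11 tert-butyl (5R)-1-bromo-5-hydroxy-4-(8-methoxy-8-oxooctyl)-2-oxo-3-[(2Z)-pent-2-en-1-yl]cyclopent-3-ene-1-carboxylate
Product: 13 methyl 8-[(4S,5R)-4-bromo-5-hydroxy-3-oxo-2-[(2Z)-pent-2-en-1-yl]cyclopent-1-en-1-yl]octanoate (CNP0306311.1), via bromo keto acid 12 (not isolated)
Conditions: TFA/CH2Cl2 (1:4), 0 °C to rt, until the C5 epimer ratio is constant; brief aq. NaHCO3 wash
Reagents that add atoms: none
Why: Acidolysis of the tert-butyl ester with loss of isobutene should give β-keto acid 12, which decarboxylates through the usual cyclic transition state to the bromo-enol (acid-mediated dealkoxycarbonylation of a β-keto ester), and ketonisation followed by acid-mediated equilibration through the enol should leave bromine at C5 trans to the C4 hydroxyl (substrate and thermodynamic control by C4), while C4 itself is untouched.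

## Compound list

1 | ethyl (4Z)-hept-4-enoate | CC/C=C\CCC(=O)OCC | starting material
2 | methyl 9-chloro-9-oxononanoate | COC(=O)CCCCCCCC(Cl)=O | starting material
3 | lithium (4Z)-1-ethoxyhepta-1,4-dien-1-olate (lithium enolate of 1) | CC/C=C\CC=C([O-])OCC.[Li+] | intermediate
4 | ethyl (4Z)-2-(9-methoxy-9-oxononanoyl)hept-4-enoate (racemic at C2) | CC/C=C\CC(C(=O)OCC)C(=O)CCCCCCCC(=O)OC | intermediate
5 | sodium Z-enolate of 4 (enolate oxygen cis to CO2Et) | CCOC(=O)/C(C/C=C\CC)=C(\[O-])CCCCCCCC(=O)OC.[Na+] | intermediate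
6 | 1-ethyl 11-methyl (2Z)-2-[(2Z)-pent-2-en-1-yl]-3-{[(trifluoromethyl)sulfonyl]oxy}undec-2-enedioate | CCOC(=O)/C(C/C=C\CC)=C(\OS(=O)(=O)C(F)(F)F)CCCCCCCC(=O)OC | intermediate
7 | tert-butyl acrylate | C=CC(=O)OC(C)(C)C | starting material
8 | 1-tert-butyl 6-ethyl (2E,4Z)-4-(8-methoxy-8-oxooctyl)-5-[(2Z)-pent-2-en-1-yl]hexa-2,4-dienedioate | CCOC(=O)/C(C/C=C\CC)=C(\C=C\C(=O)OC(C)(C)C)CCCCCCCC(=O)OC | intermediate
9 | tert-butyl (5S)-4-(8-methoxy-8-oxooctyl)-2-oxo-3-[(2Z)-pent-2-en-1-yl]-5-(4,4,5,5-tetramethyl-1,3,2-dioxaborolan-2-yl)cyclopent-3-ene-1-carboxylate (C1 epimerisable, present as its enolate) | CC/C=C\CC1=C(CCCCCCCC(=O)OC)[C@@H](B2OC(C)(C)C(C)(C)O2)C(C(=O)OC(C)(C)C)C1=O | intermediate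
10 | tert-butyl (5S)-5-hydroxy-4-(8-methoxy-8-oxooctyl)-2-oxo-3-[(2Z)-pent-2-en-1-yl]cyclopent-3-ene-1-carboxylate (C1 epimerisable) | CC/C=C\CC1=C(CCCCCCCC(=O)OC)[C@@H](O)C(C(=O)OC(C)(C)C)C1=O | intermediate
11 | tert-butyl (5R)-1-bromo-5-hydroxy-4-(8-methoxy-8-oxooctyl)-2-oxo-3-[(2Z)-pent-2-en-1-yl]cyclopent-3-ene-1-carboxylate (C1 not defined) | CC/C=C\CC1=C(CCCCCCCC(=O)OC)[C@@H](O)C(Br)(C(=O)OC(C)(C)C)C1=O | intermediate
12 | (5R)-1-bromo-5-hydroxy-4-(8-methoxy-8-oxooctyl)-2-oxo-3-[(2Z)-pent-2-en-1-yl]cyclopent-3-ene-1-carboxylic acid (C1 not defined) | CC/C=C\CC1=C(CCCCCCCC(=O)OC)[C@@H](O)C(Br)(C(=O)O)C1=O | intermediate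
13 | methyl 8-[(4S,5R)-4-bromo-5-hydroxy-3-oxo-2-[(2Z)-pent-2-en-1-yl]cyclopent-1-en-1-yl]octanoate (trans; CNP0306311.1) | CC/C=C\CC1=C(CCCCCCCC(=O)OC)[C@@H](O)[C@H](Br)C1=O | target

## Step count and risks

Total step count: 6. Longest linear sequence: 6 steps (1 to 13).

Steps most likely to fail:

1. Step 4 (the step that carries the new-method label). What may go wrong:
   - the enolate is borylated on oxygen or merely protonated on work-up instead of cyclising;
   - turnover stalls because the β-keto ester enolate chelates copper;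
   - liberated ethoxide adds in an oxa-Michael sense;
   - enantioface discrimination is poor;
   - C4 is eroded by base-mediated retro-aldol opening and reclosure during the oxidation.

   Fallback with known chemistry, setting out from 8: the standard methanol-quenched enantioselective β-borylation (CuCl, (R)-DTBM-SEGPHOS, catalytic NaOtBu, B2pin2, MeOH 2 equiv, THF) should give the isolable acyclic boronate 1-tert-butyl 6-ethyl (3S,4Z)-4-(8-methoxy-8-oxooctyl)-5-[(2Z)-pent-2-en-1-yl]-3-(4,4,5,5-tetramethyl-1,3,2-dioxaborolan-2-yl)hex-4-enedioate F1. A separate base-mediated Dieckmann cyclisation of its ester enolate (LiHMDS 2.2 equiv, THF, −78 to 0 °C) then returns to the route at 9, which is oxidised to 10 as in step 4.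

2. Step 6. What may go wrong:
   - ketonisation of the bromo-enol without convergence on the trans epimer;
   - an enol-mediated 1,5-hydrogen shift toward the 1,3-dione oxidation pattern;
   - loss of HBr under the acidic conditions.

   Fallback, setting out from 10, with decarboxylation before bromination and kinetic anti bromination:
   - TFA/CH2Cl2 should give, through the keto acid (5S)-5-hydroxy-4-(8-methoxy-8-oxooctyl)-2-oxo-3-[(2Z)-pent-2-en-1-yl]cyclopent-3-ene-1-carboxylic acid F2 (not isolated), the hydroxy enone methyl 8-[(5S)-5-hydroxy-3-oxo-2-[(2Z)-pent-2-en-1-yl]cyclopent-1-en-1-yl]octanoate F3.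
   - Silylation (TBSCl, imidazole, DMF) gives methyl 8-[(5S)-5-{[tert-butyl(dimethyl)silyl]oxy}-3-oxo-2-[(2Z)-pent-2-en-1-yl]cyclopent-1-en-1-yl]octanoate F4.
   - Kinetic enolisation at C5 with in-situ trapping (LiHMDS, TMSCl, THF, −78 °C) gives the cross-conjugated silyl dienol ether methyl 8-[(5S)-5-{[tert-butyl(dimethyl)silyl]oxy}-2-[(2Z)-pent-2-en-1-yl]-3-[(trimethylsilyl)oxy]cyclopenta-1,3-dien-1-yl]octanoate F5.
   - NBS (THF, −78 °C) should deliver bromine anti to the C4 silyloxy group to give methyl 8-[(4S,5R)-4-bromo-5-{[tert-butyl(dimethyl)silyl]oxy}-3-oxo-2-[(2Z)-pent-2-en-1-yl]cyclopent-1-en-1-yl]octanoate F6.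
   - HF·pyridine (THF, 0 °C) removes the silyl ether and returns to the route at 13.

3. Step 3. What may go wrong:
   - slow carbopalladation of the acrylate by the hindered tetrasubstituted alkenylpalladium;
   - palladium hydride induced migration or Z/E scrambling of the skipped alkene;
   - attack of the amine base on the β-triflyloxy enoate.

   Fallback, setting out from 6: the C–H alkenylation is replaced by a cross-coupling with a geometrically fixed partner. Suzuki–Miyaura coupling (Pd(PPh3)4, K3PO4, dioxane/H2O, 60 °C) with tert-butyl (2E)-3-(4,4,5,5-tetramethyl-1,3,2-dioxaborolan-2-yl)prop-2-enoate F7 returns to the route at 8. F7 is prepared from tert-butyl propiolate by copper-catalysed hydroboration (CuCl, Xantphos, NaOtBu, B2pin2, MeOH).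

Further compounds

F1 | step 4 | 1-tert-butyl 6-ethyl (3S,4Z)-4-(8-methoxy-8-oxooctyl)-5-[(2Z)-pent-2-en-1-yl]-3-(4,4,5,5-tetramethyl-1,3,2-dioxaborolan-2-yl)hex-4-enedioate | CCOC(=O)/C(C/C=C\CC)=C(\[C@@H](B1OC(C)(C)C(C)(C)O1)CC(=O)OC(C)(C)C)CCCCCCCC(=O)OC
F2 | step 6 | (5S)-5-hydroxy-4-(8-methoxy-8-oxooctyl)-2-oxo-3-[(2Z)-pent-2-en-1-yl]cyclopent-3-ene-1-carboxylic acid | CC/C=C\CC1=C(CCCCCCCC(=O)OC)[C@@H](O)C(C(=O)O)C1=O
F3 | step 6 | methyl 8-[(5S)-5-hydroxy-3-oxo-2-[(2Z)-pent-2-en-1-yl]cyclopent-1-en-1-yl]octanoate | CC/C=C\CC1=C(CCCCCCCC(=O)OC)[C@@H](O)CC1=O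
F4 | step 6 | methyl 8-[(5S)-5-{[tert-butyl(dimethyl)silyl]oxy}-3-oxo-2-[(2Z)-pent-2-en-1-yl]cyclopent-1-en-1-yl]octanoate | CC/C=C\CC1=C(CCCCCCCC(=O)OC)[C@@H](O[Si](C)(C)C(C)(C)C)CC1=O
F5 | step 6 | methyl 8-[(5S)-5-{[tert-butyl(dimethyl)silyl]oxy}-2-[(2Z)-pent-2-en-1-yl]-3-[(trimethylsilyl)oxy]cyclopenta-1,3-dien-1-yl]octanoate | CC/C=C\CC1=C(CCCCCCCC(=O)OC)[C@@H](O[Si](C)(C)C(C)(C)C)C=C1O[Si](C)(C)C
F6 | step 6 | methyl 8-[(4S,5R)-4-bromo-5-{[tert-butyl(dimethyl)silyl]oxy}-3-oxo-2-[(2Z)-pent-2-en-1-yl]cyclopent-1-en-1-yl]octanoate | CC/C=C\CC1=C(CCCCCCCC(=O)OC)[C@@H](O[Si](C)(C)C(C)(C)C)[C@H](Br)C1=O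
F7 | step 3 | tert-butyl (2E)-3-(4,4,5,5-tetramethyl-1,3,2-dioxaborolan-2-yl)prop-2-enoate | CC(C)(C)OC(=O)/C=C/B1OC(C)(C)C(C)(C)O1
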